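We decide to read the plateau of Wednesday's run as a concentration of free monomer, not as a percentage of the charge.

| flask | free monomer | initiator | remark | time |
|---|---|---|---|---|
| Wednesday's | 0.33 M | 0.34 mol% | run made earlier |  |
| elm | 0.33 M | 0.5 mol% |  | 25 h |
| birch | 1.2 M | 0.5 mol% |  | 25 h |

Wednesday's run (percent of the free monomer charged)

| time / h | monomer in chains / % |
|---|---|
| 0.333 | 9 |
| 1.00 | 19 |
| 2.00 | 30 |
| 2.50 | 32 |
| 4.00 | 42 |
| 5.00 | 40 |

(readings scatter by 1.5 percentage points)

- the average divides the monomer in chains by the number of chains begun, living and dead together
- steps thought possible: free monomer + initiator -> living end + monomer in chains; free monomer + living end -> monomer in chains + living end; monomer in chains + living end -> free monomer + living end; 2 initiator -> spent initiator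
- the earlier runs do not show the number of chains; that part of a forecast is a guess
- no earlier run changes the charge of initiator; that part of a forecast is a guess

1. which of the two ends with the longer chains by the average number of monomer units in a chain (chains begun, living or dead) ("neither" if they lie within 10%) (elm / birch / neither)
2. average number of monomer units in a chain (chains begun, living or dead) at the end, elm
3. average number of monomer units in a chain (chains begun, living or dead) at the end, birch

The last two readings of Wednesday's run average 41.0%, so:

[free monomer] at the plateau = 0.33 M × (1 − 41.0%) = 0.195 M

We call this the ceiling concentration, the [free monomer] at which a living end adds units as fast as it loses them; the usual term is equilibrium monomer concentration. One run cannot tell it from a fixed percentage, so our choice is a guess: a unit leaves at a living end, and the number of ends does not follow the length of the chains.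

We go up the ladder of times. On the first rung, as we guess, initiator begins chains or turns into spent initiator, which the readings do not show. On the second, free monomer falls to the ceiling: Wednesday's reading at 1.00 h stands at half of the plateau, with 0.00112 M of initiator charged. Elm is charged with 0.00165 M of initiator and birch with 0.00600 M. Scaling that time inversely with the initiator charge, again a guess, gives 0.680 h for elm and 0.187 h for birch. The third rung is the asked 25 h, far longer than either, so we expect both flasks at the ceiling:

monomer in chains: elm 0.33 M − 0.195 M = 0.135 M; birch 1.2 M − 0.195 M = 1.01 M

per initiator charged (0.00165 M; 0.00600 M): elm 82.0; birch 168

Initiator lost to spent initiator raises both numbers, by one factor as we guess, the loading being equal, so birch should end about twice as long as elm.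

The forecast differs, with neither as the answer and 90 for elm and 90 for birch: "Conversion is then about 43% whatever the concentration."

The simulation gives 123 for elm and 246 for birch, so birch ends with the longer chains.

    free monomer + initiator → living end + monomer in chains (k = 0.930 /M/min)
    free monomer + living end → monomer in chains + living end, rate k2*[living end]*[free monomer] (k = 12.0 /M/min)
    monomer in chains + living end → free monomer + living end, rate k3*[living end] as long as [monomer in chains] is above zero (k = 2.30 /min)
    2 initiator → spent initiator (k = 97.0 /M/min)

In birch at 25.0 h monomer in chains is made 1.00 times as fast as it is used up, and the slowest mode has a half-life of 0.235 h, far shorter than 25 h. Free monomer in birch stands at 0.192 M, where our reading of Wednesday's run put it at 0.195 M, and living ends in birch are 68.4% of the initiator charged. A neighbour of birch with 0.30 M of free monomer and 0.00150 M of initiator gets 0.105 M in chains from the ceiling, 35.0% of its charge, and with that same share of living ends a length of 102. The simulated neighbour ends with 36.1% of its charge as monomer in chains and an average of 106 units in a chain.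

The data were computed from invented constants; scatter was added.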